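**Assumption:** the target SMILES has no stereocentre (isoirigenin is achiral), so there is no configuration to set and "single enantiomer" needs no action.

## Retrosynthetic overview

1. A-ring fragment: resorcinol (1) is taken to salicylaldehyde 6 by Ir C–H borylation/oxidation, ortho-formylation, ortho-iodination and Cu-catalysed methoxylation.
2. B-ring fragment: catechol (7) is taken to aryl iodide 12 by methylation, ortho-lithiation/oxidation, MOM protection, Ir C–H borylation and iododeboronation; Sonogashira coupling with ethynyltrimethylsilane (13) gives silylalkyne 14.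
3. Key disconnection: C4–C3 and O1–C2 of the pyranone, formed together by Rh(III) aldehyde C–H activation/oxidative annulation of 6 with 14 to give 2-silylisoflavone 15. Silicon directs the aryl group to C3.
4. End game: C2 protodesilylation (16), then removal of the three MOM groups gives isoirigenin (17).
5. Ring order: both benzene rings come from 1 and 7. The pyran-4-one is the only ring built, and it is formed in the fragment union.

## Route

### A-ring fragment

**Step 1**
Reactants: 1, resorcinol
Product: 2, 1,3-bis(methoxymethoxy)benzene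
Conditions: MOMCl (2.5 equiv), i-Pr2NEt, CH2Cl2, 0 °C → rt
Reagents that add atoms: chloromethyl methyl ether, COCCl
Why: Williamson-type double O-alkylation of the phenols; MOM tolerates the later Ir, Mg, Cu, Rh and fluoride steps and is removed by mild acid at the end.

**Step 2**
Reactants: 2, 1,3-bis(methoxymethoxy)benzene
Product: 3, 3,5-bis(methoxymethoxy)phenol
Conditions: [Ir(OMe)(cod)]2 (1 mol %), dtbpy (2 mol %), B2pin2, THF, 80 °C; then aq. NaOH/H2O2, 0 °C → rt, NH4Cl work-up
Reagents that add atoms: hydrogen peroxide, OO (B2pin2 is transient; boron is not retained)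
Why: Sterically controlled Ir-catalysed aromatic C–H borylation reacts only at C5, the one C–H with no ortho substituent, and basic peroxide oxidation of the ArBpin gives the phenol without harming the MOM acetals.

**Step 3**
Reactants: 3, 3,5-bis(methoxymethoxy)phenol
Product: 4, 2-hydroxy-4,6-bis(methoxymethoxy)benzaldehyde
Conditions: MgCl2, Et3N, (CH2O)n, MeCN, reflux
Reagents that add atoms: paraformaldehyde (as formaldehyde), C=O
Why: Hansen–Skattebøl magnesium-phenoxide-directed ortho-formylation; the two ortho positions are equivalent so one regioisomer forms, and the non-acidic medium spares the MOM groups.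

**Step 4**
Reactants: 4, 2-hydroxy-4,6-bis(methoxymethoxy)benzaldehyde
Product: 5, 2-hydroxy-3-iodo-4,6-bis(methoxymethoxy)benzaldehyde
Conditions: BnMe3N+ ICl2– (1.05 equiv), CaCO3, CH2Cl2/MeOH, rt
Reagents that add atoms: benzyltrimethylammonium dichloroiodate, C[N+](C)(C)Cc1ccccc1.Cl[I-]Cl
Why: Electrophilic aromatic iodination is expected at C3, ortho to the free chelated phenol, by analogy with ortho-to-OH iodination of 5-hydroxy-7-alkoxyflavones and 2-hydroxy-4,6-dialkoxyacetophenones; CaCO3 scavenges HCl to protect MOM.

**Step 5**
Reactants: 5, 2-hydroxy-3-iodo-4,6-bis(methoxymethoxy)benzaldehyde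
Product: 6, 2-hydroxy-3-methoxy-4,6-bis(methoxymethoxy)benzaldehyde
Conditions: CuI (15 mol %), NaOMe (5 equiv), MeOH/DMF, 100 °C
Reagents that add atoms: sodium methoxide, [Na+].[O-]C
Why: Ullmann-type Cu-catalysed C–O coupling of an aryl iodide ortho to a phenoxide (the 5-halovanillin → syringaldehyde type); the aldehyde is non-enolisable and MOM ethers are base-stable.

### B-ring fragment

**Step 6**
Reactants: 7, catechol
Product: 8, 1,2-dimethoxybenzene (veratrole)
Conditions: MeI (2.5 equiv), K2CO3, acetone, reflux
Reagents that add atoms: iodomethane, CI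
Why: Exhaustive Williamson O-methylation.

**Step 7**
Reactants: 8, 1,2-dimethoxybenzene
Product: 9, 2,3-dimethoxyphenol
Conditions: n-BuLi, TMEDA, Et2O, 0 °C → rt; B(OMe)3, –78 °C → rt; then H2O2, AcOH, 0 °C
Reagents that add atoms: hydrogen peroxide, OO (trimethyl borate is transient)
Why: Methoxy-directed ortho-lithiation of veratrole at C3, borate trapping and oxidative C–B to C–O conversion.

**Step 8**
Reactants: 9, 2,3-dimethoxyphenol
Product: 10, 1,2-dimethoxy-3-(methoxymethoxy)benzene
Conditions: MOMCl, i-Pr2NEt, CH2Cl2, 0 °C → rt
Reagents that add atoms: chloromethyl methyl ether, COCCl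
Why: O-alkylation; masking the phenol prevents O-borylation and ortho-direction in the next step and matches the final acid deprotection.

**Step 9**
Reactants: 10, 1,2-dimethoxy-3-(methoxymethoxy)benzene
Product: 11, 2-[3,4-dimethoxy-5-(methoxymethoxy)phenyl]-4,4,5,5-tetramethyl-1,3,2-dioxaborolane
Conditions: [Ir(OMe)(cod)]2 (1 mol %), dtbpy (2 mol %), B2pin2, THF, 80 °C
Reagents that add atoms: bis(pinacolato)diboron, CC1(C)OB(OC1(C)C)B1OC(C)(C)C(C)(C)O1
Why: Sterically controlled Ir-catalysed C–H borylation of a 1,2,3-trisubstituted arene occurs only at C5, giving the 1,3,4,5-pattern that electrophilic substitution cannot reach.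

**Step 10**
Reactants: 11, the aryl pinacol boronate
Product: 12, 5-iodo-1,2-dimethoxy-3-(methoxymethoxy)benzene
Conditions: CuI (10 mol %), 1,10-phenanthroline (20 mol %), KI, MeOH/H2O, air, 80 °C
Reagents that add atoms: potassium iodide, [K+].[I-]
Why: Cu-mediated ipso-iododeboronation proceeds through B-to-Cu transmetalation, so it is position-specific and avoids ring C–H iodination of the electron-rich arene; neutral conditions keep MOM.

**Step 11**
Reactants: 12, 5-iodo-1,2-dimethoxy-3-(methoxymethoxy)benzene; 13, ethynyltrimethylsilane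
Product: 14, {[3,4-dimethoxy-5-(methoxymethoxy)phenyl]ethynyl}trimethylsilane
Conditions: PdCl2(PPh3)2 (2 mol %), CuI (4 mol %), Et3N, THF, 50 °C
Reagents that add atoms: none (13 is a reactant)
Why: Sonogashira coupling of an aryl iodide with a terminal alkyne.

### Fragment union and end game

**Step 12**
Reactants: 6, 2-hydroxy-3-methoxy-4,6-bis(methoxymethoxy)benzaldehyde; 14, the aryl(trimethylsilyl)alkyne (1.3 equiv)
Product: 15, 3-[3,4-dimethoxy-5-(methoxymethoxy)phenyl]-8-methoxy-5,7-bis(methoxymethoxy)-2-(trimethylsilyl)-4H-chromen-4-one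
Conditions: [Cp*RhCl2]2 (2.5 mol %), AgSbF6 (10 mol %), Cu(OAc)2 (2.2 equiv), NaOAc (1 equiv), t-AmOH, 90 °C, N2
Reagents that add atoms: none
Why: Proposed new method: phenoxide-directed, carboxylate-assisted Cp*Rh(III) cleavage of the aldehydic C–H gives a five-membered acyl-rhodacycle; 1,2-insertion of the aryl(silyl)alkyne should place Rh on the silicon-bearing carbon (α-silyl stabilisation of C–Rh and the bulky SiMe3 kept away from the forming C–C bond, as in Larock-type heteroannulations), so the acyl carbon bonds to the aryl-bearing carbon; C–O reductive elimination from the seven-membered oxarhodacycle closes the pyranone and Cu(II) reoxidises Rh(I). The closest known reaction type is the Rh-catalysed oxidative annulation of salicylaldehydes with internal alkynes to 2,3-disubstituted chromones, which with aryl/alkyl alkynes puts aryl at C2; using a silylalkyne to reverse this and reach the 3-aryl (isoflavone) pattern is the untested part.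

**Step 13**
Reactants: 15, the 2-silylisoflavone
Product: 16, 3-[3,4-dimethoxy-5-(methoxymethoxy)phenyl]-8-methoxy-5,7-bis(methoxymethoxy)-4H-chromen-4-one
Conditions: TBAF (1.2 equiv), AcOH (1.2 equiv), wet THF, 0 °C → rt
Reagents that add atoms: none
Why: Fluoride-induced protodesilylation of a vinylsilane whose carbon is α to the ring oxygen and β to the carbonyl; the AcOH buffer supplies the proton and suppresses nucleophilic opening of the pyranone at C2.

**Step 14**
Reactants: 16, the tri-MOM isoflavone
Product: 17, isoirigenin, 5,7-dihydroxy-3-(3-hydroxy-4,5-dimethoxyphenyl)-8-methoxy-4H-chromen-4-one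
Conditions: 3 M aq. HCl/MeOH–THF, 50 °C
Reagents that add atoms: none
Why: Acid-catalysed acetal hydrolysis of the three MOM ethers; these conditions are far milder than the hot HI/HBr that causes Wessely–Moser 8-OMe to 6-OMe isomerisation, and the methyl ethers are untouched.

## Compound list

1 | resorcinol | Oc1cccc(O)c1 | starting material
2 | 1,3-bis(methoxymethoxy)benzene | COCOc1cccc(OCOC)c1 | intermediate
3 | 3,5-bis(methoxymethoxy)phenol | COCOc1cc(O)cc(OCOC)c1 | intermediate
4 | 2-hydroxy-4,6-bis(methoxymethoxy)benzaldehyde | COCOc1cc(OCOC)c(C=O)c(O)c1 | intermediate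
5 | 2-hydroxy-3-iodo-4,6-bis(methoxymethoxy)benzaldehyde | COCOc1cc(OCOC)c(C=O)c(O)c1I | intermediate
6 | 2-hydroxy-3-methoxy-4,6-bis(methoxymethoxy)benzaldehyde | COCOc1cc(OCOC)c(C=O)c(O)c1OC | intermediate
7 | catechol | Oc1ccccc1O | starting material
8 | 1,2-dimethoxybenzene | COc1ccccc1OC | intermediate
9 | 2,3-dimethoxyphenol | COc1cccc(O)c1OC | intermediate
10 | 1,2-dimethoxy-3-(methoxymethoxy)benzene | COCOc1cccc(OC)c1OC | intermediate
11 | 2-[3,4-dimethoxy-5-(methoxymethoxy)phenyl]-4,4,5,5-tetramethyl-1,3,2-dioxaborolane | COCOc1cc(B2OC(C)(C)C(C)(C)O2)cc(OC)c1OC | intermediate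
12 | 5-iodo-1,2-dimethoxy-3-(methoxymethoxy)benzene | COCOc1cc(I)cc(OC)c1OC | intermediate
13 | ethynyltrimethylsilane | C#C[Si](C)(C)C | starting material
14 | {[3,4-dimethoxy-5-(methoxymethoxy)phenyl]ethynyl}trimethylsilane | COCOc1cc(C#C[Si](C)(C)C)cc(OC)c1OC | intermediate
15 | 3-[3,4-dimethoxy-5-(methoxymethoxy)phenyl]-8-methoxy-5,7-bis(methoxymethoxy)-2-(trimethylsilyl)-4H-chromen-4-one | COCOc1cc(-c2c([Si](C)(C)C)oc3c(OC)c(OCOC)cc(OCOC)c3c2=O)cc(OC)c1OC | intermediate
16 | 3-[3,4-dimethoxy-5-(methoxymethoxy)phenyl]-8-methoxy-5,7-bis(methoxymethoxy)-4H-chromen-4-one | COCOc1cc(-c2coc3c(OC)c(OCOC)cc(OCOC)c3c2=O)cc(OC)c1OC | intermediate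
17 | isoirigenin | COc1cc(-c2coc3c(OC)c(O)cc(O)c3c2=O)cc(O)c1OC | target

## Summary

**Total steps:** 14 (A-ring branch 5, B-ring branch 6, union and end game 3).

**Longest linear sequence:** 9 steps (7 → 8 → 9 → 10 → 11 → 12 → 14 → 15 → 16 → 17), which is 9 of 14.

**Three steps most likely to fail**

1. **Step 12 (proposed new Rh(III) annulation).** Risks are the opposite insertion regiochemistry (2-aryl-3-silyl product), desilylative alkyne homocoupling under Cu(II), and partial MOM loss. Fallback with known chemistry: convert aldehyde 6 to the methyl ketone (MeMgBr, then MnO2 or DMP), form the enaminone with DMF-DMA, cyclise with I2 to 3-iodo-8-methoxy-5,7-bis(methoxymethoxy)chromone, and run a Suzuki–Miyaura coupling with boronate 11 (Pd(dppf)Cl2, K2CO3, dioxane/H2O). This gives 16 directly, followed by step 14.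

2. **Step 4 (iodination regiochemistry).** Risk is attack at C5 (para to OH, between the two OMOM groups) or di-iodination. Fallback: avoid electrophilic substitution. Convert phenol 3 to its O-diethylcarbamate, use carbamate/MOM-cooperative ortho-lithiation (s-BuLi/TMEDA, –78 °C), trap with B(OMe)3/H2O2 and methylate (MeI), then cleave the carbamate to give 2-methoxy-3,5-bis(methoxymethoxy)phenol. Mg-mediated formylation at its single free ortho position then gives 6 unambiguously.

3. **Step 5 (Ullmann methoxylation of a di-ortho-substituted iodophenol).** Risk is hydrodeiodination or slow coupling. Fallback: Cu-catalysed hydroxylation of 5 (CuI/8-hydroxyquinoline, KOH, DMSO/H2O) to 2,3-dihydroxy-4,6-bis(methoxymethoxy)benzaldehyde, then chemoselective methylation of the 3-OH (MeI 1 equiv, K2CO3, DMF). The 2-OH is hydrogen-bonded to the aldehyde and is less reactive.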